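**Plan**
- Retrosynthesis: C10=CH2 is cut back to a C10 ketone. The cyclopentane bond C5–C9 is then traced back to the C5–C10 bond of a trans-decalin cis-9,10-diol 9-mesylate (ring B = C5–C6–C7–C8–C9–C10). Then C13–C14, C8–C14, C3–C4 and C1–C10 are cut, back to (R)-carvone.
- Forward: the carvone ring becomes ring B. Ring A is annulated (alkylation at C10, HAT radical closure C4→C3). The side chain is built on a temporary γ-lactone (C9–O to C15) by a Michael addition/hydroxylation with a chiral butenolide.
- Last ring event: a semipinacol 1,2-shift contracts ring B to the cyclopentane and at the same time expands ring A to the cycloheptanone; methylenation ends the route.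
- Enabling feature: C10 is a tertiary carbinol next to the secondary C9 sulfonate. In the trans-decalin chair the ring-fusion bond C5–C10 is antiperiplanar to the equatorial C9–O bond.
- Stereochemistry: C5 from (R)-carvone; C10–O by hydroxylation then alkylation anti to isopropenyl; C8 by alkylation anti to axial 10-OBn; C9–O by axial hydride attack; C14 by α-face attack on the fused lactone enolate; C13 by anti addition to the (5S)-menthyloxybutenolide; C12 by trans hydroxylation; C9–H by inversion in the key step.

Key step: step 14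

Remark (locants): from compound 8 on, atoms carry the locants of the target carbocycle: C1–C3 = (CH2)3, C4 = CMe2, C5 = CH, C6/C7 = CH2, C8 = C–CH3, C9 = CH, C10 = the carbon that ends as C=CH2, C14 = side-chain CH, C15 = CH2O, C13/C16/C11/C12 = lactone CH, OCH2, C=O, CHO. β is the face of ring B that carries the C8 methyl group, α the other face. Compounds 1–7 use carvone numbering (carvone C6 becomes C10).

Remark (assumption): 16 is the enantiomer of the common (5R)-5-(l-menthyloxy)-2(5H)-furanone and is taken as a purchasable reagent.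

**Step 1**
Reactants: 1 (R)-(−)-carvone
Product: 3 trans-6-hydroxycarvone, via lithium dienolate 2 (not isolated)
Conditions: LDA, THF, −78 °C; 2-(phenylsulfonyl)-3-phenyloxaziridine, −78 °C; H2O
Reagents that add atoms: trans-2-(phenylsulfonyl)-3-phenyloxaziridine, O=S(=O)(c1ccccc1)N1OC1c1ccccc1
Why: Kinetic α′-deprotonation gives the cross-conjugated dienolate, whose Davis enolate hydroxylation should place OH trans to the isopropenyl group; this centre (the later C10) becomes planar again in step 3, so only C5 of carvone carries stereochemical information forward.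

**Step 2**
Reactants: 3 trans-6-hydroxycarvone
Product: 4 trans-6-(benzyloxy)carvone
Conditions: BnBr, Ag2O, CH2Cl2, rt
Reagents that add atoms: benzyl bromide, BrCc1ccccc1
Why: Silver(I) oxide Williamson benzylation etherifies the ketol without forming its enolate; the benzyl ether carries the C10 oxygen through the enolate and radical steps and leaves by hydrogenolysis in step 12.

**Step 3**
Reactants: 4 trans-6-(benzyloxy)carvone; 5 ethyl 2-(bromomethyl)acrylate
Product: 7 C6-alkylated benzyloxycarvone acrylate ester (OBn cis to isopropenyl), via lithium enolate 6 (not isolated)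
Conditions: LDA, THF, −78 °C; 5, DMPU, −78 → −40 °C
Reagents that add atoms: none
Why: Kinetic α′-enolate formation and SN2′ (addition–elimination) allylation should create the quaternary C10; A(1,2) strain against the in-plane OBn turns the isopropenyl group pseudoaxial, so the electrophile enters anti to it and OBn ends cis to isopropenyl (the future trans ring fusion with axial 10-OBn).

**Step 4**
Reactants: 7 C6-alkylated benzyloxycarvone acrylate ester
Product: 8 ethyl 10β-(benzyloxy)-4,4,8-trimethyl-9-oxo-5αH-octal-7-ene-2-carboxylate (trans-fused; C2 not controlled)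
Conditions: Fe(acac)3 (30 mol %), PhSiH3, EtOH/(CH2OH)2, 60 °C
Reagents that add atoms: none
Why: Iron hydride HAT (Mukaiyama-type reductive olefin coupling, intramolecular Giese addition) turns the isopropenyl group into the tertiary C4 radical, which should close ring A by 6-endo-trig attack on the acrylate CH2 (C3); the C5/C10 relationship fixes the trans fusion, the gem-dimethyl group comes from the isopropenyl unit, and the C2 centre is removed in step 6.

**Step 5**
Reactants: 8 bicyclic enone ethyl ester
Product: 9 10β-(benzyloxy)-4,4,8-trimethyl-9-oxo-5αH-octal-7-ene-2-carboxylic acid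
Conditions: LiOH, THF/MeOH/H2O, rt; 1 M HCl
Reagents that add atoms: lithium hydroxide, [Li+].[OH-]
Why: Saponification of the ester that served only to activate the radical acceptor; the enone and the tertiary benzyl ether should be stable to aqueous hydroxide at room temperature.

**Step 6**
Reactants: 9 bicyclic enone acid
Product: 10 10β-(benzyloxy)-4,4,8-trimethyl-5αH-octal-7-en-9-one (trans-fused)
Conditions: 9-mesityl-10-phenylacridinium BF4 (5 mol %), (PhS)2 (10 mol %), i-Pr2NEt (20 mol %), CF3CH2OH, 450 nm, rt
Reagents that add atoms: none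
Why: Acridinium photoredox hydrodecarboxylation (carboxylate oxidation, loss of CO2, hydrogen-atom transfer from thiophenol to the secondary C2 radical) removes the helper carboxyl group and with it the uncontrolled C2 centre.

**Step 7**
Reactants: 10 trans-fused benzyloxy enone; 11 ethyl bromoacetate
Product: 13 ethyl [10β-(benzyloxy)-4,4,8β-trimethyl-9-oxo-5αH-decalin-8α-yl]acetate, via lithium enolate 12 (not isolated)
Conditions: L-Selectride, THF, −78 °C; 11, DMPU, −78 → 0 °C
Reagents that add atoms: none
Why: Conjugate hydride reduction of the β-unsubstituted enone (carbonyl shielded by quaternary C10) gives the regiodefined C8 enolate, whose alkylation should occur anti to the axial 10β-benzyloxy group, setting quaternary C8 with β-methyl and α-CH2CO2Et (reductive alkylation of an enone).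

**Step 8**
Reactants: 13 keto ester
Product: 15 trans-fused γ-lactone of the 9β-hydroxy acid (C15 carbonyl; C14 = CH2), via hydroxy ester 14 (not isolated)
Conditions: NaBH4, MeOH/THF, 0 °C → rt; TsOH (cat.), PhMe, 60 °C
Reagents that add atoms: none
Why: Borohydride should attack the hindered C9 ketone along the axial α-trajectory because the β-face is flanked by the axial 8β-methyl and 10β-benzyloxy groups, giving the equatorial 9β-alcohol, which lactonises onto the equatorial acetate arm (temporary ring that fixes C14 in step 9 and stores the C9 oxygen).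

**Step 9**
Reactants: 15 trans-fused γ-lactone; 16 (5S)-5-(d-menthyloxy)-2(5H)-furanone
Product: 19 Michael/hydroxylation adduct (C13 substituent trans to 12-OH and to 16-O-menthyl; H14 β), via lithium lactone enolate 17 (not isolated), via lithium adduct enolate 18 (not isolated)
Conditions: LDA, THF, −78 °C; 16, −78 °C; 2-(phenylsulfonyl)-3-phenyloxaziridine, −78 → −40 °C; H2O
Reagents that add atoms: trans-2-(phenylsulfonyl)-3-phenyloxaziridine, O=S(=O)(c1ccccc1)N1OC1c1ccccc1
Why: Tandem Michael addition/electrophilic enolate hydroxylation: the lactone enolate should attack the butenolide β-carbon (C13) from its own α-face, anti to the axial 8β-methyl (sets C14); the butenolide is attacked anti to its menthyloxy group (sets C13, auxiliary control); the oxaziridine enters anti to the new C13 substituent (sets C12 trans).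

**Step 10**
Reactants: 19 Michael/hydroxylation adduct
Product: 22 triol lactone (9β-OH; C15H2OH; (3S,4R)-3-hydroxy-2-oxooxolan-4-yl on C14), via potassium carboxylate 20 (not isolated), via triol carboxylate 21 (not isolated)
Conditions: NaBH4, KOH, EtOH, 0 °C → rt; evaporate; LiBH4, THF, 0 → 40 °C; 2 M HCl, rt
Reagents that add atoms: none
Why: Hydroxide opens the acyl acetal to the carboxylate and the C16 aldehyde, which borohydride should reduce before C13 can epimerise (menthol is released); the carboxylate is inert to LiBH4, which reduces the remaining hindered lactone to C15H2OH and the free 9β-alcohol, and acid closes the γ-lactone between C11 and the C16 hydroxyl (chemoselective lactone reduction with a carboxylate as transient protection).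

**Step 11**
Reactants: 22 triol lactone
Product: 23 12,15-diacetate of 22
Conditions: Ac2O, pyridine, 0 °C → rt
Reagents that add atoms: acetic anhydride, CC(=O)OC(C)=O
Why: Acylation of the primary C15 alcohol and of the activated α-hydroxy-lactone C12 alcohol; the C9 alcohol, flanked by quaternary C8 and C10, should remain free.

**Step 12**
Reactants: 23 diacetate
Product: 24 9β,10β-diol diacetate (trans-decalin cis-diol)
Conditions: H2 (1 atm), Pd(OH)2/C, EtOAc, rt
Reagents that add atoms: none
Why: Hydrogenolysis of the tertiary benzyl ether frees the C10 hydroxyl; no alkene is present at this stage and the acetates and the lactone are inert.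

**Step 13**
Reactants: 24 cis-diol diacetate
Product: 25 9β-mesylate of 24 (10β-OH free)
Conditions: MsCl, Et3N, CH2Cl2, −20 °C
Reagents that add atoms: methanesulfonyl chloride, CS(=O)(=O)Cl
Why: Sulfene-type mesylation should reach the hindered secondary C9 alcohol while the tertiary C10 alcohol does not react, giving the cis-hydroxy mesylate needed for the key step.

**Step 14**
Reactants: 25 cis-hydroxy mesylate
Product: 26 cis-fused perhydroazulen-10-one (target with C10=O in place of C10=CH2)
Conditions: LiClO4, CaCO3, THF, 50 °C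
Reagents that add atoms: none
Why: LiClO4-assisted ionisation of the equatorial C9 mesylate is concerted with a 1,2-shift of C5 from C10 to C9, pushed by the axial C10 hydroxyl, which becomes the C10 ketone (semipinacol mechanism). The closest known reaction type is the pinacol-type rearrangement of cis-1,2-diol monosulfonates used to turn decalins into hydroazulenones. The cyclopentane (C5–C6–C7–C8–C9) is closed by this suprafacial 1,2-alkyl shift, that is by contraction of six-membered ring B with expulsion of C10, and the same shift expands ring A to the seven-membered ketone ring (C1–C4, C5, C9, C10). C9 is formed with inversion (C5 enters anti to the leaving mesylate), which should place H9 cis to H5, and C5 migrates with retention; C8 and the side-chain centres are untouched. The step needs C5 rather than C1 to migrate and no shift of C7 or methyl from C8: in the rigid trans-decalin chair only the C5–C10 bond of the carbinol carbon is antiperiplanar to the equatorial C9–O bond and only that shift is assisted by the oxygen lone pair, and the cis (axial/equatorial) OH/OMs arrangement rules out epoxide formation.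

**Step 15**
Reactants: 26 cis-fused perhydroazulen-10-one
Product: 27 target CNP0234964.1
Conditions: Zn, CH2Br2, TiCl4, THF/CH2Cl2, 0 °C → rt
Reagents that add atoms: dibromomethane, BrCBr
Why: Takai–Lombardo methylenation (non-basic gem-dimetallic reagent, selective for ketones over esters and lactones) should convert the C10 ketone into the exocyclic methylene without enolising the adjacent C9 centre, so the cis ring fusion is kept.

**Compound list**
1 | (R)-(−)-carvone, (5R)-2-methyl-5-(prop-1-en-2-yl)cyclohex-2-en-1-one | CC(=C)[C@@H]1CC=C(C)C(=O)C1 | starting material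
2 | lithium cross-conjugated dienolate of 1 (O–Li on C1, C1=C6) | CC(=C)[C@@H]1CC=C(C)C(O[Li])=C1 | intermediate (not isolated)
3 | trans-6-hydroxycarvone, (5S,6S)-6-hydroxy-2-methyl-5-(prop-1-en-2-yl)cyclohex-2-en-1-one | CC(=C)[C@@H]1CC=C(C)C(=O)[C@H]1O | intermediate
4 | trans-6-(benzyloxy)carvone, (5S,6S)-6-(benzyloxy)-2-methyl-5-(prop-1-en-2-yl)cyclohex-2-en-1-one | CC(=C)[C@@H]1CC=C(C)C(=O)[C@H]1OCc2ccccc2 | intermediate
5 | ethyl 2-(bromomethyl)acrylate | C=C(CBr)C(=O)OCC | starting material
6 | lithium dienolate of 4 (C6 planar) | CC(=C)[C@@H]1CC=C(C)C(O[Li])=C1OCc2ccccc2 | intermediate (not isolated)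
7 | ethyl 2-{[1-(benzyloxy)-3-methyl-2-oxo-6-(prop-1-en-2-yl)cyclohex-3-en-1-yl]methyl}acrylate, OBn cis and acrylate arm trans to isopropenyl | CC(=C)[C@@H]1CC=C(C)C(=O)[C@@]1(OCc2ccccc2)CC(=C)C(=O)OCC | intermediate
8 | ethyl 10β-(benzyloxy)-4,4,8-trimethyl-9-oxo-5αH-octal-7-ene-2-carboxylate (trans-fused; C2 epimers) | CC1(C)CC(C(=O)OCC)C[C@]2(OCc3ccccc3)C(=O)C(C)=CC[C@@H]12 | intermediate
9 | 10β-(benzyloxy)-4,4,8-trimethyl-9-oxo-5αH-octal-7-ene-2-carboxylic acid (C2 epimers) | CC1(C)CC(C(=O)O)C[C@]2(OCc3ccccc3)C(=O)C(C)=CC[C@@H]12 | intermediate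
10 | 10β-(benzyloxy)-4,4,8-trimethyl-5αH-octal-7-en-9-one (trans-fused enone) | CC1(C)CCC[C@]2(OCc3ccccc3)C(=O)C(C)=CC[C@@H]12 | intermediate
11 | ethyl bromoacetate | CCOC(=O)CBr | starting material
12 | lithium C8=C9 enolate of the 7,8-dihydro derivative of 10 | CC1(C)CCC[C@]2(OCc3ccccc3)C(O[Li])=C(C)CC[C@@H]12 | intermediate (not isolated)
13 | ethyl [10β-(benzyloxy)-4,4,8β-trimethyl-9-oxo-5αH-decalin-8α-yl]acetate | CC1(C)CCC[C@]2(OCc3ccccc3)C(=O)[C@](C)(CC(=O)OCC)CC[C@@H]12 | intermediate
14 | ethyl [10β-(benzyloxy)-9β-hydroxy-4,4,8β-trimethyl-5αH-decalin-8α-yl]acetate | CC1(C)CCC[C@]2(OCc3ccccc3)[C@@H](O)[C@](C)(CC(=O)OCC)CC[C@@H]12 | intermediate (not isolated)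
15 | [10β-(benzyloxy)-9β-hydroxy-4,4,8β-trimethyl-5αH-decalin-8α-yl]acetic acid γ-lactone (trans-fused) | CC1(C)CCC[C@]2(OCc3ccccc3)[C@H]4OC(=O)C[C@]4(C)CC[C@@H]12 | intermediate
16 | (5S)-5-{[(1S,2R,5S)-2-isopropyl-5-methylcyclohexyl]oxy}furan-2(5H)-one, (5S)-5-(d-menthyloxy)-2(5H)-furanone | O=C1C=C[C@@H](O[C@@H]2[C@@H](C(C)C)CC[C@H](C)C2)O1 | starting material
17 | lithium enolate of 15 (C14=C15–OLi) | CC1(C)CCC[C@]2(OCc3ccccc3)[C@H]4OC(O[Li])=C[C@]4(C)CC[C@@H]12 | intermediate (not isolated)
18 | lithium enolate (C12=C11–OLi) of the Michael adduct of 17 and 16 | CC1(C)CCC[C@]2(OCc3ccccc3)[C@H]4OC(=O)[C@H]([C@@H]5[C@@H](O[C@@H]6[C@@H](C(C)C)CC[C@H](C)C6)OC(O[Li])=C5)[C@]4(C)CC[C@@H]12 | intermediate (not isolated)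
19 | lactone 15 bearing at C14 (H β) the 3-hydroxy-5-(d-menthyloxy)-2-oxooxolan-4-yl ring, C13 substituent trans to 12-OH and to 16-O-menthyl | CC1(C)CCC[C@]2(OCc3ccccc3)[C@H]4OC(=O)[C@H]([C@@H]5[C@@H](O[C@@H]6[C@@H](C(C)C)CC[C@H](C)C6)OC(=O)[C@H]5O)[C@]4(C)CC[C@@H]12 | intermediate
20 | potassium carboxylate: lactone of 15 retained, C14 bearing CH(CH2OH)–CH(OH)–CO2K | CC1(C)CCC[C@]2(OCc3ccccc3)[C@H]4OC(=O)[C@H]([C@H](CO)[C@H](O)C(=O)[O-])[C@]4(C)CC[C@@H]12.[K+] | intermediate (not isolated)
21 | potassium carboxylate with 9β-OH, C15H2OH, C16H2OH and 12-OH free, 10β-OBn | CC1(C)CCC[C@]2(OCc3ccccc3)[C@@H](O)[C@](C)([C@H](CO)[C@H](CO)[C@H](O)C(=O)[O-])CC[C@@H]12.[K+] | intermediate (not isolated)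
22 | triol lactone: 10β-(benzyloxy)-9β-hydroxy-4,4,8β-trimethyl-5αH-decalin with 8α-[(14R)-CH(CH2OH)] bearing (3S,4R)-3-hydroxy-2-oxooxolan-4-yl | CC1(C)CCC[C@]2(OCc3ccccc3)[C@@H](O)[C@](C)([C@H](CO)[C@@H]5COC(=O)[C@H]5O)CC[C@@H]12 | intermediate
23 | 12,15-di-O-acetate of 22 | CC1(C)CCC[C@]2(OCc3ccccc3)[C@@H](O)[C@](C)([C@H](COC(C)=O)[C@@H]5COC(=O)[C@H]5OC(C)=O)CC[C@@H]12 | intermediate
24 | 9β,10β-dihydroxy-4,4,8β-trimethyl-5αH-decalin carrying the 12,15-diacetoxy lactone side chain at C8α | CC1(C)CCC[C@]2(O)[C@@H](O)[C@](C)([C@H](COC(C)=O)[C@@H]5COC(=O)[C@H]5OC(C)=O)CC[C@@H]12 | intermediate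
25 | 9β-methanesulfonate of 24 (10β-OH free) | CC1(C)CCC[C@]2(O)[C@@H](OS(C)(=O)=O)[C@](C)([C@H](COC(C)=O)[C@@H]5COC(=O)[C@H]5OC(C)=O)CC[C@@H]12 | intermediate
26 | cis-fused (5α-H, 9α-H) 4,4,8β-trimethylperhydroazulen-10-one with the (12S,13R,14R)-diacetoxy lactone side chain at C8α | O=C1CCCC(C)(C)[C@@H]2CC[C@@](C)([C@H](COC(C)=O)[C@@H]3COC(=O)[C@H]3OC(C)=O)[C@H]12 | intermediate
27 | CNP0234964.1: 10-methylene analogue of 26 (5α-H, 9α-H, 8β-CH3; 12S,13R,14R) | C=C1CCCC(C)(C)[C@@H]2CC[C@@](C)([C@H](COC(C)=O)[C@@H]3COC(=O)[C@H]3OC(C)=O)[C@H]12 | target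

**Step count and risks**
Total step count: 15. Longest linear sequence: 15 steps, from (R)-carvone (1) to 27.

Steps most likely to fail:

Step 9. The lithium enolate 17 and the butenolide 16 are both hindered and both chiral, so the addition may be slow, may revert (retro-Michael), or may show poor facial selectivity if the two partners are a mismatched pair; proton transfer before the oxidation is a further risk. Fallback, from 15 back to 19: the C13–C14 bond would be made under Lewis acid control through an open transition state. Lactone 15 is converted (LDA, TBSCl, THF/DMPU, −78 °C) into the tert-butyldimethylsilyl ketene acetal F1. Mukaiyama–Michael addition of this to 16 (TBSOTf cat., CH2Cl2, −78 °C) should give the silyl ketene acetal of the adduct F2. Rubottom oxidation of this (DMDO, acetone, −78 °C; then HF·pyridine) returns to 19.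

Step 10. The hindered C15 lactone may be saponified by KOH before LiBH4 is added, which would make it inert to the hydride, or hydride may reduce the wrong carbonyl; lactonisation could also go to the six-membered ring. Fallback, from 19 back to 22: the C11 carboxyl is masked as an amide instead of a salt. 19 is first taken (NaBH4, KOH, EtOH; then HCl) to the bis-lactone F3, in which menthol is gone and both lactones are closed. Pyrrolidine (THF, rt) should open only the unhindered α-hydroxy-γ-lactone to give the pyrrolidine hydroxy amide F4. LiBH4 (THF) then reduces the remaining lactone, which tertiary amides survive, to the amide tetraol F5. TsOH (PhMe, 80 °C) relactonises the γ-hydroxy amide with loss of pyrrolidine to 22.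

Step 14. The doubly neopentyl C9 sulfonate may fail to ionise with clean C5 migration: incomplete sulfonylation upstream, a competing shift of C7 from C8, or elimination would all divert material. Fallback, from 24 back to 26: the same skeletal change is made by an α-ketol rearrangement. Diol 24 is oxidised (Dess–Martin periodinane, CH2Cl2) to the 10β-hydroxy-9-ketone F6. Lewis-acid α-ketol rearrangement (BF3·OEt2, CH2Cl2, 0 °C → rt) should move C5 from C10 to the C9 carbonyl carbon and give the ring-contracted 9-hydroxy-10-ketone F7. SmI2 (THF/MeOH, −78 °C, no HMPA, so that the α-acetoxy lactone is spared) removes the tertiary 9-hydroxyl. Protonation of the samarium enolate, followed if needed by equilibration with DBU, is expected to favour the cis-fused ketone 26, in which C10 is anti to the bulky C14 substituent on C8.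

**Further compounds**
F1 | step 9 | tert-butyldimethylsilyl ketene acetal of lactone 15 | CC1(C)CCC[C@]2(OCc3ccccc3)[C@H]4OC(O[Si](C)(C)C(C)(C)C)=C[C@]4(C)CC[C@@H]12
F2 | step 9 | silyl ketene acetal (2-silyloxy-4,5-dihydrofuran) of the Mukaiyama–Michael adduct of F1 and 16 | CC1(C)CCC[C@]2(OCc3ccccc3)[C@H]4OC(=O)[C@H]([C@@H]5[C@@H](O[C@@H]6[C@@H](C(C)C)CC[C@H](C)C6)OC(O[Si](C)(C)C(C)(C)C)=C5)[C@]4(C)CC[C@@H]12
F3 | step 10 | bis-lactone: C15/9-O lactone retained, (3S,4R)-3-hydroxy-2-oxooxolan-4-yl on C14 | CC1(C)CCC[C@]2(OCc3ccccc3)[C@H]4OC(=O)[C@H]([C@@H]5COC(=O)[C@H]5O)[C@]4(C)CC[C@@H]12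
F4 | step 10 | pyrrolidine hydroxy amide (C11 amide, C16H2OH, 12-OH; C15 lactone intact) | CC1(C)CCC[C@]2(OCc3ccccc3)[C@H]4OC(=O)[C@H]([C@H](CO)[C@H](O)C(=O)N5CCCC5)[C@]4(C)CC[C@@H]12
F5 | step 10 | pyrrolidine amide tetraol (9β-OH, C15H2OH, C16H2OH, 12-OH) | CC1(C)CCC[C@]2(OCc3ccccc3)[C@@H](O)[C@](C)([C@H](CO)[C@H](CO)[C@H](O)C(=O)N5CCCC5)CC[C@@H]12
F6 | step 14 | 10β-hydroxy-9-oxo decalin with the diacetoxy lactone side chain | CC1(C)CCC[C@]2(O)C(=O)[C@](C)([C@H](COC(C)=O)[C@@H]5COC(=O)[C@H]5OC(C)=O)CC[C@@H]12
F7 | step 14 | ring-contracted 9-hydroxy-perhydroazulen-10-one (9-OH in place of H9 of 26) | O=C1CCCC(C)(C)[C@@H]2CC[C@@](C)([C@H](COC(C)=O)[C@@H]3COC(=O)[C@H]3OC(C)=O)[C@]12O
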